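## The problem

The target is a germacranolide. Its ten-membered carbocycle (C1–C10) carries trisubstituted epoxides at C1–C10 and C4–C5 and is fused at C6–C7 to a butenolide whose tetrasubstituted alkene is C7=C11. C13 is an acetoxymethyl group, and C8 carries the ester of (R)-3-chloro-2-hydroxy-2-methylpropanoic acid.

There are six ring stereocentres (C1, C10, C4, C5, C6, C8) and one in the side chain. C4, C5 and C6 can be bought with the ring. The crown conformation of a 1(10)E-germacrene sends a peracid to the outer face and so fixes C1/C10. C8 has no sp3 neighbour that could direct it, so only the way the ten-membered ring covers one face of a planar precursor can set it. The side-chain centre is too remote to be induced and has to be purchased.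

Several groups are fragile. The epoxides open transannularly in acid. H-6 is the γ-hydrogen of the butenolide and sits next to the 4,5-epoxide, so base threatens epimerisation and β-elimination through the 2-oxidofuran. The allylic C13 acetate can migrate or be displaced, and the chlorohydrin closes to a glycidate in base.

The enabling feature is that the oxygens at C8 and C13 lie 1,4 and cis across C7=C11. This is the pattern left when the O–O bond of a 3,6-dihydro-1,2-dioxine is reduced, and that dioxine is the singlet-oxygen adduct of the diene C8=C7–C11=C13, which the lactone ring locks s-cis. The real work is therefore to make this diene from a C8-unoxidised germacranolide with the right regiochemistry (C8–H, not C6–H) and a defined C7=C8 geometry.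

## Retrosynthesis

**C8 ester.** The acyl C–O bond at C8 is cut last, giving alcohol 11 and the silyl-protected acid 14; the target 17 then follows from ester 16 by desilylation. Acylating late keeps the base-sensitive chlorohydrin out of all earlier steps. The triethylsilyl ether stops self-acylation and glycidate formation and comes off with buffered fluoride, which the epoxides tolerate. The forward step must acylate a hindered allylic alcohol without moving the C13 acetate. Acid 14 comes from the purchased acid 12 through the bis-silyl derivative 13.

**C13 acetate.** Cutting the acetyl C–O bond leads to diol 10. Acetylating before the C8 acylation uses the large rate gap between the primary C13 hydroxyl and the ring-flanked secondary C8 hydroxyl, so no protecting group is needed.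

**O–O bond.** Diol 10 is the reduction product of endoperoxide 9. A neutral reductant is required because C8–H in 9 is acidic and base would trigger a Kornblum–DeLaMare isomerisation.

**C8–O and C13–O (key).** Both bonds are cut together, leading to diene 8 and singlet oxygen. Against stepwise allylic oxidation at C8, this cut delivers both oxygens, their cis relation and the position of the alkene in one operation, and it removes one stereocentre and one ring. The forward reaction must add to one face only, which the 7E geometry of 8 should ensure.

**Diene.** The C7=C8 and C11=C13 π bonds of 8 are traced to the allylic alcohol 5 by a 1,4-dehydration through sulfenate 6 and the C7 sulfoxide 7. The obvious neighbour, base-induced 1,4-dehydrobromination of bromide 3, is rejected for three reasons. H-6 is the more acidic γ-hydrogen, its removal opens the adjacent epoxide or leads to the wrong diene, and a planar dienolate offers no control of alkene geometry. The sulfoxide route removes hydrogen intramolecularly and syn from C7, which addresses all three points.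

**C13 oxygen and C7=C11.** Alcohol 5 comes from bromide 3 by displacement with formate (formate ester 4) and mild methanolysis. Bromide 3 comes from 1β,10α-epoxyparthenolide 2 by allylic bromination with transposition. Compound 2 has a single allylic hydrogen (H-7), so a radical substitution has only one site to choose. Bromine addition followed by elimination was set aside because the elimination could instead run toward C13.

**C1–C10 epoxide.** Compound 2 is the peracid epoxide of parthenolide 1, which supplies the ring, the lactone and C4, C5 and C6. Epoxidising first also removes the only alkene that could later compete for bromine or singlet oxygen.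

## Roads not taken

**Alternative 1:** Here C7–C8 is cut. A C8 α-alkoxy carbanion, made by tin–lithium exchange in a thirteen-membered cyclic allyl ether, attacks C7 as O–C13 breaks (Still–Wittig shift), contracting the ring to the germacratriene A1.
- Merits: the ten-membered ring is made without a direct medium-ring closure, and the C8 oxygen is placed by construction, whereas the chosen plan relies on a facial preference in a photooxygenation.
- Weak points: A1 is still far from the target. C12 is an ether that must become the lactone carbonyl. The alkene is at 11(13) and must move to 7(11), which erases the C7 centre the rearrangement just set. C13 is not yet oxygenated, and both ring alkenes remain to be epoxidised on a triene that is prone to Cope rearrangement and transannular cyclisation.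
- Comparison: the macrocyclic precursor alone would cost more steps than the whole chosen route, which starts with the ring, lactone and three stereocentres in place.

**Alternative 2:** Here the C6–O bond is cut. A P450 monooxygenase of the germacranolide lactone-synthase type (CYP71 family) would hydroxylate C6–H on the α face and the alcohol would close onto C12, giving A2.
- Merits: in step economy after the key step this road is better than the chosen one. A2 already has the 8α-hydroxyl, the C13 acetate and the 7(11)-alkene, so only two outer-face epoxidations and one acylation would remain, and C8 would be inherited.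
- Weak points: the known enzymes accept an 11(13)-unsaturated acid without C8 or C13 oxygen, whereas this substrate has a tetrasubstituted conjugated alkene and two extra oxygen functions at the site of reaction. Turnover cannot be defended without enzyme engineering. The open-chain substrate also needs its own enantioselective C8 reduction and a differentiation of two geminal methyl groups.
- Comparison: the chosen plan sets purely chemical, individually precedented steps from a purchasable chiral-pool lactone against this.

**Alternative 3:** Here C2=C3 is cut. A ruthenium alkylidene (second-generation Grubbs catalyst) would join two vinyl oxirane termini and close the ten-membered ring to A3.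
- Merits: the route is convergent. Both epoxides and C8 would be set beforehand by reliable asymmetric chemistry, so the stereochemical risk is lower than in the chosen plan.
- Weak points: ten-membered ring-closing metathesis is unfavourable, and carbenes next to epoxides are poor partners. The new 2Z alkene must then be hydrogenated without hydrogenolysis of two allylic epoxide C–O bonds or the allylic acetate. The open-chain precursor with six stereocentres is long.
- Comparison: the chosen plan has one uncertain stereochemical event but no medium-ring closure at all.

Key step: step 5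

Assumption: (R)-3-chloro-2-hydroxy-2-methylpropanoic acid (12) is taken as a purchasable single enantiomer, like its 3-bromo analogue; the configuration at sulfur in 7 has no bearing on the route and is left open.

## Steps

Step 1
Reactants: 1 parthenolide
Product: 2 1β,10α-epoxyparthenolide (1β,10α:4α,5β-diepoxygermacr-11(13)-en-12,6α-olide)
Conditions: mCPBA (1.1 equiv), CH2Cl2, 0 °C
Reagents that add atoms: 3-chloroperoxybenzoic acid, OOC(=O)c1cccc(Cl)c1
Why: Prilezhaev epoxidation; the electron-rich 1(10)E alkene reacts while the conjugated methylene does not, and the peracid approaches the outer face of the crown conformer, which sets C1 and C10 as the 1β,10α-epoxide.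

Step 2
Reactants: 2 1β,10α-epoxyparthenolide
Product: 3 13-bromo-1β,10α:4α,5β-diepoxygermacr-7(11)-en-12,6α-olide
Conditions: NBS (1.05 equiv), AIBN (cat.), PhCF3, 80 °C
Reagents that add atoms: N-bromosuccinimide, BrN1C(=O)CCC1=O
Why: Wohl–Ziegler allylic bromination with allylic transposition; H-7 is the only allylic hydrogen, and the C7–C11–C13 radical takes bromine at the unhindered C13 terminus, which returns the alkene to conjugation as the tetrasubstituted butenolide. C6 is untouched and no base is present.

Step 3
Reactants: 3 13-bromo-1β,10α:4α,5β-diepoxygermacr-7(11)-en-12,6α-olide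
Product: 5 13-hydroxy-1β,10α:4α,5β-diepoxygermacr-7(11)-en-12,6α-olide, via 13-formyloxy butenolide 4 (not isolated)
Conditions: HCO2Cs, DMF, rt; then MeOH, KHCO3 (cat.), 0 °C to rt
Reagents that add atoms: caesium formate, [Cs+].[O-]C=O
Why: SN2 displacement of a primary allylic bromide by a non-basic oxygen nucleophile (attack at the fully substituted C7 is blocked), then transesterification of the labile formate. The conditions are mild enough to leave H-6 and the neighbouring epoxide alone.

Step 4
Reactants: 5 13-hydroxy-1β,10α:4α,5β-diepoxygermacr-7(11)-en-12,6α-olide
Product: 8 (7E)-1β,10α:4α,5β-diepoxygermacra-7,11(13)-dien-12,6α-olide, via 13-O-sulfenate 6 (not isolated), via C7 sulfoxide 7 (not isolated)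
Conditions: 2,4-(O2N)2C6H3SCl (1.3 equiv), Et3N (1.2 equiv), ClCH2CH2Cl, −20 °C, then 40 °C
Reagents that add atoms: none
Why: 1,4-Dehydration of an allylic alcohol: O-sulfenylation, [2,3]-sigmatropic sulfenate-to-sulfoxide shift (the Mislow–Evans rearrangement run toward the sulfoxide) that places sulfur on C7 and restores the 11(13)-methylene, then thermal syn-elimination of the electron-poor aryl sulfoxide with a C8 hydrogen. Sulfoxide eliminations prefer a methylene hydrogen over a methine on an oxygen-bearing carbon, so C6–H is spared, and a syn-elimination in a medium ring passes through a transition state with the ring carbons C6 and C9 anticlinal, which should give the trans (7E) alkene.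

Step 5
Reactants: 8 (7E)-1β,10α:4α,5β-diepoxygermacra-7,11(13)-dien-12,6α-olide
Product: 9 8α,13-epidioxy-1β,10α:4α,5β-diepoxygermacr-7(11)-en-12,6α-olide
Conditions: O2, 5,10,15,20-tetraphenylporphyrin (cat.), CH2Cl2, green LED, −20 °C
Reagents that add atoms: dioxygen (as singlet oxygen), O=O
Why: The excited sensitiser transfers energy to O2, and singlet oxygen adds in a concerted, suprafacial [4+2] cycloaddition to C8 and C13 of the diene, which the lactone holds s-cis; C8–O and C13–O form together and the alkene moves to C7=C11. The closest known reaction type is the dye-sensitised photooxygenation of 1,2-dialkylidenecycloalkanes and other s-cis-locked 1,3-dienes to 3,6-dihydro-1,2-dioxines. The one new ring, the six-membered 1,2-dioxine, closes by cycloaddition, both ring bonds being made on one face, and is annulated to the butenolide across C7–C11. The one new stereocentre, C8, is set by the face of approach: in the 7E diene C6 and C9 are trans across C7=C8, so the C5–C4–C3–C2–C1–C10 bridge has to cross the diene face on the side of C5, and oxygen can reach only the opposite face (that of H-6), which gives the 8α C–O bond. The step needs cycloaddition to outrun the ene reaction with the allylic hydrogens at C9 and C6; the locked s-cis geometry favours cycloaddition, and both ring alkenes are already epoxides, so no isolated trisubstituted alkene competes. The diene is conjugated to the lactone carbonyl and may add slowly, hence low temperature, dilute solution and a halogenated solvent in which singlet oxygen is long-lived. No amine is present, because the product has an acidic C8–H next to the peroxide.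

Step 6
Reactants: 9 8α,13-epidioxy-1β,10α:4α,5β-diepoxygermacr-7(11)-en-12,6α-olide
Product: 10 8α,13-dihydroxy-1β,10α:4α,5β-diepoxygermacr-7(11)-en-12,6α-olide
Conditions: thiourea (1.5 equiv), MeOH, 0 °C to rt
Reagents that add atoms: none
Why: Thiourea reduction of an endoperoxide to the cis-2-ene-1,4-diol by nucleophilic attack at oxygen; the medium is neutral, so no Kornblum–DeLaMare rearrangement occurs and the C8 configuration is kept.

Step 7
Reactants: 10 8α,13-dihydroxy-1β,10α:4α,5β-diepoxygermacr-7(11)-en-12,6α-olide
Product: 11 13-acetoxy-8α-hydroxy-1β,10α:4α,5β-diepoxygermacr-7(11)-en-12,6α-olide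
Conditions: AcCl (1.1 equiv), 2,4,6-collidine, CH2Cl2, −78 °C
Reagents that add atoms: acetyl chloride, CC(=O)Cl
Why: Kinetically controlled acylation; the primary allylic C13 hydroxyl is far more accessible than the secondary C8 hydroxyl flanked by the ring, and acetyl chloride with collidine at low temperature is a known primary-selective acetylation.

Step 8
Reactants: 12 (R)-3-chloro-2-hydroxy-2-methylpropanoic acid
Product: 14 (R)-3-chloro-2-methyl-2-(triethylsilyloxy)propanoic acid, via bis-silyl derivative 13 (not isolated)
Conditions: TESOTf (2.3 equiv), 2,6-lutidine, CH2Cl2, 0 °C; then K2CO3, MeOH–H2O, 0 °C; work-up at pH 4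
Reagents that add atoms: triethylsilyl trifluoromethanesulfonate, CC[Si](CC)(CC)OS(=O)(=O)C(F)(F)F
Why: Silyl triflate silylation of both the acid and the hindered tertiary alcohol, then selective hydrolysis of the much more labile silyl ester; the stereocentre is not involved and no free alkoxide is formed next to the chloride.

Step 9
Reactants: 11 13-acetoxy-8α-hydroxy-1β,10α:4α,5β-diepoxygermacr-7(11)-en-12,6α-olide; 14 (R)-3-chloro-2-methyl-2-(triethylsilyloxy)propanoic acid
Product: 16 13-acetoxy-8α-[(R)-3-chloro-2-methyl-2-(triethylsilyloxy)propanoyloxy]-1β,10α:4α,5β-diepoxygermacr-7(11)-en-12,6α-olide, via mixed anhydride 15 (not isolated)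
Conditions: 14, 2,4,6-Cl3C6H2COCl, Et3N, THF, rt; then 11, DMAP (0.3 equiv), toluene, rt
Reagents that add atoms: none
Why: Yamaguchi esterification; the mixed anhydride transfers the hindered acyl group to the secondary allylic alcohol under DMAP catalysis with retention at C8, and the silyl ether prevents self-acylation and glycidate formation.

Step 10
Reactants: 16 13-acetoxy-8α-[(R)-3-chloro-2-methyl-2-(triethylsilyloxy)propanoyloxy]-1β,10α:4α,5β-diepoxygermacr-7(11)-en-12,6α-olide
Product: 17 13-acetoxy-8α-[(R)-3-chloro-2-hydroxy-2-methylpropanoyloxy]-1β,10α:4α,5β-diepoxygermacr-7(11)-en-12,6α-olide (target)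
Conditions: Et3N·3HF, THF, 0 °C to rt
Reagents that add atoms: none
Why: Fluoride-induced cleavage of the silyl ether in an amine-buffered, weakly acidic medium; the tertiary hydroxyl is protonated as it is released, so the chlorohydrin cannot close, and the acetate, ester, butenolide and epoxides should be stable.

## Compound list

1 | parthenolide (4α,5β-epoxygermacra-1(10)E,11(13)-dien-12,6α-olide) | C=C1[C@@H]2CC/C(C)=C/CC[C@@]3(C)O[C@@H]3[C@H]2OC1=O | starting material
2 | 1β,10α-epoxyparthenolide (1β,10α:4α,5β-diepoxygermacr-11(13)-en-12,6α-olide) | C=C1[C@@H]2CC[C@@]3(C)O[C@@H]3CC[C@@]3(C)O[C@@H]3[C@H]2OC1=O | intermediate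
3 | 13-bromo-1β,10α:4α,5β-diepoxygermacr-7(11)-en-12,6α-olide | BrCC1=C2CC[C@@]3(C)O[C@@H]3CC[C@@]3(C)O[C@@H]3[C@H]2OC1=O | intermediate
4 | 13-formyloxy-1β,10α:4α,5β-diepoxygermacr-7(11)-en-12,6α-olide | O=COCC1=C2CC[C@@]3(C)O[C@@H]3CC[C@@]3(C)O[C@@H]3[C@H]2OC1=O | intermediate
5 | 13-hydroxy-1β,10α:4α,5β-diepoxygermacr-7(11)-en-12,6α-olide | OCC1=C2CC[C@@]3(C)O[C@@H]3CC[C@@]3(C)O[C@@H]3[C@H]2OC1=O | intermediate
6 | 13-(2,4-dinitrophenylsulfanyloxy)-1β,10α:4α,5β-diepoxygermacr-7(11)-en-12,6α-olide (O-sulfenate of 5) | O=[N+]([O-])c1ccc(SOCC2=C3CC[C@@]4(C)O[C@@H]4CC[C@@]4(C)O[C@@H]4[C@H]3OC2=O)c([N+](=O)[O-])c1 | intermediate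
7 | 7-(2,4-dinitrophenylsulfinyl)-1β,10α:4α,5β-diepoxygermacr-11(13)-en-12,6α-olide, sulfur on the face of H-6, configuration at sulfur open | C=C1[C@@]2(S(=O)c3ccc(cc3[N+](=O)[O-])[N+](=O)[O-])CC[C@@]3(C)O[C@@H]3CC[C@@]3(C)O[C@@H]3[C@H]2OC1=O | intermediate
8 | (7E)-1β,10α:4α,5β-diepoxygermacra-7,11(13)-dien-12,6α-olide | C=C1/C2=C\C[C@@]3(C)O[C@@H]3CC[C@@]3(C)O[C@@H]3[C@H]2OC1=O | intermediate
9 | 8α,13-epidioxy-1β,10α:4α,5β-diepoxygermacr-7(11)-en-12,6α-olide | O1OCC2=C3[C@@H]1C[C@@]4(C)O[C@@H]4CC[C@@]4(C)O[C@@H]4[C@H]3OC2=O | intermediate
10 | 8α,13-dihydroxy-1β,10α:4α,5β-diepoxygermacr-7(11)-en-12,6α-olide | OCC1=C2[C@@H](O)C[C@@]3(C)O[C@@H]3CC[C@@]3(C)O[C@@H]3[C@H]2OC1=O | intermediate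
11 | 13-acetoxy-8α-hydroxy-1β,10α:4α,5β-diepoxygermacr-7(11)-en-12,6α-olide | CC(=O)OCC1=C2[C@@H](O)C[C@@]3(C)O[C@@H]3CC[C@@]3(C)O[C@@H]3[C@H]2OC1=O | intermediate
12 | (R)-3-chloro-2-hydroxy-2-methylpropanoic acid | OC(=O)[C@@](C)(O)CCl | starting material
13 | triethylsilyl (R)-3-chloro-2-methyl-2-(triethylsilyloxy)propanoate | CC[Si](CC)(CC)OC(=O)[C@@](C)(O[Si](CC)(CC)CC)CCl | intermediate
14 | (R)-3-chloro-2-methyl-2-(triethylsilyloxy)propanoic acid | OC(=O)[C@@](C)(O[Si](CC)(CC)CC)CCl | intermediate
15 | (R)-3-chloro-2-methyl-2-(triethylsilyloxy)propanoic 2,4,6-trichlorobenzoic anhydride | O=C(OC(=O)[C@@](C)(O[Si](CC)(CC)CC)CCl)c1c(Cl)cc(Cl)cc1Cl | intermediate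
16 | 13-acetoxy-8α-[(R)-3-chloro-2-methyl-2-(triethylsilyloxy)propanoyloxy]-1β,10α:4α,5β-diepoxygermacr-7(11)-en-12,6α-olide | CC(=O)OCC1=C2[C@@H](OC(=O)[C@@](C)(O[Si](CC)(CC)CC)CCl)C[C@@]3(C)O[C@@H]3CC[C@@]3(C)O[C@@H]3[C@H]2OC1=O | intermediate
17 | 13-acetoxy-8α-[(R)-3-chloro-2-hydroxy-2-methylpropanoyloxy]-1β,10α:4α,5β-diepoxygermacr-7(11)-en-12,6α-olide (CNP0255009.1) | CC(=O)OCC1=C2[C@@H](OC(=O)[C@@](C)(O)CCl)C[C@@]3(C)O[C@@H]3CC[C@@]3(C)O[C@@H]3[C@H]2OC1=O | target

## Step count and risk

Total: 10 steps. Longest linear sequence: 9 steps (steps 1–7, 9 and 10 from parthenolide); step 8 is a one-step side branch.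

**Step 5 (key).** Three things are most likely to go wrong. The ene-type hydroperoxidation at C7=C8 may compete. The electron-poor diene may add so slowly that it dimerises or undergoes a 1,5-hydrogen shift from C9 to C13. Any 7Z isomer in the diene would open the other face and erode the C8 configuration. Fallback: diene 8 is epoxidised at the more electron-rich C7=C8 bond with dimethyldioxirane from the same open face, giving the 7,8-epoxy-11(13)-ene F1. Opening of this vinyl epoxide with acetic acid under Pd(PPh3)4 catalysis (zerovalent palladium, Tsuji–Trost 1,4-addition) should put acetate on C13, return the alkene to C7=C11 and leave the C8 hydroxyl with its configuration. The route is rejoined at 11, and steps 6 and 7 are skipped.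

**Step 4.** The sulfenate-to-sulfoxide shift may stall because C7 is fully substituted and electron-poor. The syn-elimination may run toward H-6 and give the enol lactone, or give the cis C7=C8 bond. Triethylamine may deprotonate C6 and open the 4,5-epoxide. Fallback: alcohol 5 is converted with methyl chloroformate and pyridine into the 13-methyl carbonate F2, which is subjected to Pd2(dba)3 and PBu3 in warm THF. This 1,4-elimination through a π-allylpalladium intermediate loses CO2 and methanol without any added base and returns to diene 8.

**Step 2.** The radical chain may add bromine across the methylene instead of substituting. The product may be brominated again at C8. Traces of HBr may open an epoxide. Fallback: epoxide 2 is treated with bromine in CH2Cl2 in the dark to give the 11β,13-dibromide F3. Anti-elimination of H-7 and the C11 bromine with DBU at low temperature then gives bromide 3. The weak point of this ionic sequence is elimination toward C13 instead of into the ring.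

**Step 9.** Acyl transfer to the hindered C8 hydroxyl may be slow enough for the C13 acetyl group to migrate, for the lactone to translactonise to the 12,8-olide, or for elimination to start. Fallback: alcohol 11 is oxidised with Dess–Martin periodinane to the 8-ketone F4. Luche reduction (NaBH4, CeCl3·7H2O) from the exposed face is expected to give the 8β-alcohol F5; if it returns the 8α-alcohol, that is 11 again and nothing is lost. Mitsunobu esterification of F5 with acid 14 (PPh3, DIAD) then forms the ester with inversion and rejoins the route at 16. The same Mitsunobu closure would take any 8β-epimer of 11 arising from a facial leak in step 5 directly to 16.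

## Further compounds

F1 | step 5 | 7,8-epoxy-1β,10α:4α,5β-diepoxygermacr-11(13)-en-12,6α-olide, new epoxide oxygen on the face of H-6 | C=C1[C@@]24O[C@H]2C[C@@]3(C)O[C@@H]3CC[C@@]3(C)O[C@@H]3[C@H]4OC1=O
F2 | step 4 | 13-(methoxycarbonyloxy)-1β,10α:4α,5β-diepoxygermacr-7(11)-en-12,6α-olide | COC(=O)OCC1=C2CC[C@@]3(C)O[C@@H]3CC[C@@]3(C)O[C@@H]3[C@H]2OC1=O
F3 | step 2 | 11β,13-dibromo-1β,10α:4α,5β-diepoxygermacran-12,6α-olide | BrC[C@@]1(Br)[C@@H]2CC[C@@]3(C)O[C@@H]3CC[C@@]3(C)O[C@@H]3[C@H]2OC1=O
F4 | step 9 | 13-acetoxy-8-oxo-1β,10α:4α,5β-diepoxygermacr-7(11)-en-12,6α-olide | CC(=O)OCC1=C2C(=O)C[C@@]3(C)O[C@@H]3CC[C@@]3(C)O[C@@H]3[C@H]2OC1=O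
F5 | step 9 | 13-acetoxy-8β-hydroxy-1β,10α:4α,5β-diepoxygermacr-7(11)-en-12,6α-olide | CC(=O)OCC1=C2[C@H](O)C[C@@]3(C)O[C@@H]3CC[C@@]3(C)O[C@@H]3[C@H]2OC1=O
A1 | alternative 1 | 8-hydroxy-6-(tert-butyldimethylsilyloxy)germacra-1(10)E,4E,11(13)-trien-12-yl 4-methoxybenzyl ether | C=C(COCc1ccc(OC)cc1)[C@@H]1[C@@H](O)C/C(C)=C/CC/C(C)=C/[C@H]1O[Si](C)(C)C(C)(C)C
A2 | alternative 2 | 13-acetoxy-8α-hydroxygermacra-1(10)E,4E,7(11)-trien-12,6α-olide | CC(=O)OCC1=C2[C@@H](O)C/C(C)=C/CC/C(C)=C/[C@H]2OC1=O
A3 | alternative 3 | (2Z)-13-acetoxy-8α-(tert-butyldimethylsilyloxy)-1β,10α:4α,5β-diepoxygermacra-2,7(11)-dien-12,6α-olide | CC(=O)OCC1=C2[C@@H](O[Si](C)(C)C(C)(C)C)C[C@@]3(C)O[C@@H]3/C=C\[C@@]3(C)O[C@@H]3[C@H]2OC1=O
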